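## Retrosynthetic overview

1. The only ring to be built is the pyranone ring C (O1–C2–C3–C4–C4a–C8a) of the flavone. The strategy rests on C4a and O1 being a neighbouring carbon/oxygen nucleophile pair of a 1,3,5-trioxygenated A ring, while C4–C3–C2 is a 1,3-dielectrophile that already carries the C3 prenyl group and the B ring.
2. Cutting C4–C4a and O1–C2 gives phloroglucinol and an α-prenyl aroylacetate. The threefold symmetry of phloroglucinol leaves no A-ring regiochemistry to control.
3. The ketoester is made from 2-methoxyhydroquinone: C-acetylation para to OMe, bis-MOM protection, Claisen carbethoxylation, C-prenylation.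
4. Ring order: rings A and B are bought, ring C is closed in the key step. The end game is methylation of O7 (O5 is chelated) and cleavage of the two MOM ethers.

Key step: step 5

Remark on the chemistry: the target has no stereocentre and no configurationally stable axis, so it is a single achiral compound and no stereocontrol is needed. The only stereogenic carbon on the way, the α-carbon of 8, is labile and becomes sp2 in step 5.

## Route

Step 1
Reactants: 1 2-methoxyhydroquinone; 2 acetic acid
Product: 3 1-(2,5-dihydroxy-4-methoxyphenyl)ethan-1-one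
Conditions: BF3·OEt2 (3 equiv), AcOH, 90 °C, Ar; then H2O
Reagents that add atoms: none
Why: BF3-mediated Friedel–Crafts C-acylation of a phenol by acetic acid (Nencki type) should go to the ring carbon para to the methoxy group and ortho to the C4 hydroxyl, the most activated and least hindered site, and stop at the mono-ketone because the chelated ortho-hydroxy ketone deactivates the ring.

Step 2
Reactants: 3 1-(2,5-dihydroxy-4-methoxyphenyl)ethan-1-one
Product: 4 1-[4-methoxy-2,5-bis(methoxymethoxy)phenyl]ethan-1-one
Conditions: NaH (2.5 equiv), MOMCl (2.5 equiv), DMF, 0 °C to rt, Ar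
Reagents that add atoms: chloromethyl methyl ether (MOMCl), COCCl
Why: Williamson-type O-alkylation of both sodium phenoxides, with NaH chosen so that the hydroxyl hydrogen-bonded to the acetyl group is also deprotonated and capped, gives the base-stable acetals needed for steps 3 to 6.

Step 3
Reactants: 4 1-[4-methoxy-2,5-bis(methoxymethoxy)phenyl]ethan-1-one; 5 diethyl carbonate
Product: 6 ethyl 3-[4-methoxy-2,5-bis(methoxymethoxy)phenyl]-3-oxopropanoate
Conditions: NaH (3 equiv), (EtO)2CO (5 equiv), THF, reflux; then AcOH, 0 °C
Reagents that add atoms: none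
Why: Crossed Claisen condensation of the methyl ketone enolate with non-enolisable diethyl carbonate is pulled to completion by deprotonation of the β-ketoester formed, and aryl MOM ethers are inert to NaH and ethoxide.

Step 4
Reactants: 6 ethyl 3-[4-methoxy-2,5-bis(methoxymethoxy)phenyl]-3-oxopropanoate; 7 prenyl bromide (1-bromo-3-methylbut-2-ene)
Product: 8 ethyl 2-[4-methoxy-2,5-bis(methoxymethoxy)benzoyl]-5-methylhex-4-enoate (racemic, labile α-carbon)
Conditions: NaH (1.0 equiv), THF, 0 °C; then 7 (0.95 equiv), 0 °C to rt
Reagents that add atoms: none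
Why: SN2 C-alkylation of the stabilised β-ketoester enolate by the soft allylic bromide should stop after one prenyl group because base and bromide are limiting and the mono-alkylated ketoester is less acidic and more hindered; the new α-carbon is racemic, which is without consequence since it becomes sp2 in step 5.

Step 5
Reactants: 8 ethyl 2-[4-methoxy-2,5-bis(methoxymethoxy)benzoyl]-5-methylhex-4-enoate; 9 phloroglucinol (anhydrous)
Product: 13 5,7-dihydroxy-2-[4-methoxy-2,5-bis(methoxymethoxy)phenyl]-3-(3-methylbut-2-en-1-yl)-4H-chromen-4-one, via aroyl(prenyl)ketene 10 (not isolated), via 2-acylphloroglucinol diketone 11 (not isolated), via 2-hydroxychromanone hemiketal 12 (not isolated)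
Conditions: 9 (2 equiv), neat melt, 240 °C, Ar sweep (EtOH and H2O distilled off), 10–15 min, microwave or preheated bath
Reagents that add atoms: none
Why: Thermal loss of ethanol from the enol of 8 should give the acylketene 10, which is captured at a ring carbon of the strongly nucleophilic phloroglucinol (an acid-free C-acylation) to give the diketone 11 and so forms C4–C4a. A hydroxyl ortho to the new acyl group then adds to the B-ring ketone in a 6-exo-trig closure (O1–C2) to the hemiketal 12, which loses water to the conjugated pyranone. The closest known reaction is the Mentzer thermal chromone synthesis, the neutral counterpart of the Pechmann and Simonis condensations, which is established for phloroglucinol with aroylacetates and for α-alkyl β-ketoesters. No stereocentre is formed, and the labile α-carbon of 8 ends as sp2 C3. The step needs chromone over 4-arylcoumarin and survival of the prenyl and MOM groups: the absence of acid favours ketene C-acylation over transesterification and Pechmann closure, the short neutral melt spares the acid-labile groups, and the MOM group on O2' prevents the B ring from closing onto C4. The symmetry of 9 makes all three ring carbons equivalent, and the excess of 9 suppresses a second acylation.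

Step 6
Reactants: 13 5,7-dihydroxy-2-[4-methoxy-2,5-bis(methoxymethoxy)phenyl]-3-(3-methylbut-2-en-1-yl)-4H-chromen-4-one
Product: 14 5-hydroxy-7-methoxy-2-[4-methoxy-2,5-bis(methoxymethoxy)phenyl]-3-(3-methylbut-2-en-1-yl)-4H-chromen-4-one
Conditions: MeI (1.1 equiv), K2CO3 (1.2 equiv), acetone, rt, Ar
Reagents that add atoms: iodomethane, CI
Why: Williamson O-methylation should take place at O7 only, because the 7-hydroxyl is a vinylogous acid para to C4=O and is ionised by K2CO3, whereas the 5-hydroxyl is held in a hydrogen bond to the C4 carbonyl and is poorly nucleophilic.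

Step 7
Reactants: 14 5-hydroxy-7-methoxy-2-[4-methoxy-2,5-bis(methoxymethoxy)phenyl]-3-(3-methylbut-2-en-1-yl)-4H-chromen-4-one
Product: 15 artoindonesianin Q, 2-(2,5-dihydroxy-4-methoxyphenyl)-5-hydroxy-7-methoxy-3-(3-methylbut-2-en-1-yl)-4H-chromen-4-one
Conditions: HCl (ca. 0.5 M in MeOH, degassed), 40 °C, Ar
Reagents that add atoms: none
Why: Acid-catalysed transacetalisation of the two aryl MOM ethers to methanol (acetal cleavage) is run dilute, oxygen-free and warm rather than hot, so that the trisubstituted prenyl alkene is not attacked and the liberated hydroquinone is not oxidised.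

## Compound list

1 | 2-methoxyhydroquinone (2-methoxybenzene-1,4-diol) | COc1cc(O)ccc1O | starting material
2 | acetic acid | CC(=O)O | starting material
3 | 1-(2,5-dihydroxy-4-methoxyphenyl)ethan-1-one | CC(=O)c1cc(O)c(OC)cc1O | intermediate
4 | 1-[4-methoxy-2,5-bis(methoxymethoxy)phenyl]ethan-1-one | CC(=O)c1cc(OCOC)c(OC)cc1OCOC | intermediate
5 | diethyl carbonate | CCOC(=O)OCC | starting material
6 | ethyl 3-[4-methoxy-2,5-bis(methoxymethoxy)phenyl]-3-oxopropanoate | CCOC(=O)CC(=O)c1cc(OCOC)c(OC)cc1OCOC | intermediate
7 | prenyl bromide (1-bromo-3-methylbut-2-ene) | CC(C)=CCBr | starting material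
8 | ethyl 2-[4-methoxy-2,5-bis(methoxymethoxy)benzoyl]-5-methylhex-4-enoate (racemic) | CCOC(=O)C(CC=C(C)C)C(=O)c1cc(OCOC)c(OC)cc1OCOC | intermediate
9 | phloroglucinol (benzene-1,3,5-triol) | Oc1cc(O)cc(O)c1 | starting material
10 | 2-[4-methoxy-2,5-bis(methoxymethoxy)benzoyl]-5-methylhexa-1,4-dien-1-one (acylketene, not isolated) | O=C=C(CC=C(C)C)C(=O)c1cc(OCOC)c(OC)cc1OCOC | intermediate
11 | 1-[4-methoxy-2,5-bis(methoxymethoxy)phenyl]-2-(3-methylbut-2-en-1-yl)-3-(2,4,6-trihydroxyphenyl)propane-1,3-dione (racemic, not isolated) | O=C(c1c(O)cc(O)cc1O)C(CC=C(C)C)C(=O)c1cc(OCOC)c(OC)cc1OCOC | intermediate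
12 | 2,5,7-trihydroxy-2-[4-methoxy-2,5-bis(methoxymethoxy)phenyl]-3-(3-methylbut-2-en-1-yl)-2,3-dihydro-4H-chromen-4-one (mixture of diastereomers, not isolated) | Oc1cc(O)c2c(c1)OC(O)(c1cc(OCOC)c(OC)cc1OCOC)C(CC=C(C)C)C2=O | intermediate
13 | 5,7-dihydroxy-2-[4-methoxy-2,5-bis(methoxymethoxy)phenyl]-3-(3-methylbut-2-en-1-yl)-4H-chromen-4-one | Oc1cc(O)c2c(=O)c(CC=C(C)C)c(-c3cc(OCOC)c(OC)cc3OCOC)oc2c1 | intermediate
14 | 5-hydroxy-7-methoxy-2-[4-methoxy-2,5-bis(methoxymethoxy)phenyl]-3-(3-methylbut-2-en-1-yl)-4H-chromen-4-one | COc1cc(O)c2c(=O)c(CC=C(C)C)c(-c3cc(OCOC)c(OC)cc3OCOC)oc2c1 | intermediate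
15 | artoindonesianin Q | COc1cc(O)c2c(=O)c(CC=C(C)C)c(-c3cc(O)c(OC)cc3O)oc2c1 | target

## Step count and risk

Total step count: 7. Longest linear sequence: 7 steps (1 to 15).

**Step 5 (key step).** The ketene may form more slowly than the melt degrades the substrate. The ortho acetal oxygen may capture the ketene or the ester within the molecule with loss of the methoxymethyl group, which would drain material towards 4-hydroxycoumarin-type products. O-acylation of 9 followed by closure onto the ketone would lead into the coumarin series. The hindered diketone may also cyclodehydrate too slowly for the MOM groups to survive.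

Fallback: a Baker–Venkataraman assembly of the same C2–C3–C4 unit, which sets out from 4 and comes back to the route at the target 15.
- Ketone 4 is degraded by the haloform reaction (NaOBr, aq NaOH/dioxane, 0 °C, then cold acidification to pH 4) to 4-methoxy-2,5-bis(methoxymethoxy)benzoic acid F1.
- Commercial 2',6'-dihydroxy-4'-methoxyacetophenone (CC(=O)c1c(O)cc(OC)cc1O) is mono-protected (MOMCl 1.1 equiv, iPr2NEt, CH2Cl2) to 1-[2-hydroxy-4-methoxy-6-(methoxymethoxy)phenyl]ethan-1-one F2; the second hydroxyl stays chelated.
- EDC·HCl/DMAP joins F1 and F2 to the aryl ester 2-acetyl-5-methoxy-3-(methoxymethoxy)phenyl 4-methoxy-2,5-bis(methoxymethoxy)benzoate F3.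
- KOH in pyridine at 50 °C brings about the Baker–Venkataraman acyl shift to 1-[2-hydroxy-4-methoxy-6-(methoxymethoxy)phenyl]-3-[4-methoxy-2,5-bis(methoxymethoxy)phenyl]propane-1,3-dione F4.
- Prenyl bromide 7 with K2CO3 in acetone alkylates the central carbon to 1-[2-hydroxy-4-methoxy-6-(methoxymethoxy)phenyl]-3-[4-methoxy-2,5-bis(methoxymethoxy)phenyl]-2-(3-methylbut-2-en-1-yl)propane-1,3-dione F5.
- Dilute HCl in MeOH closes the pyranone through the A-ring hydroxyl that is already free, dehydrates, and removes the three MOM groups to give 15. O7 carries its methyl group from the start, so steps 6 and 7 are not needed.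

**Step 7.** Protic acid may add water, methanol or HCl across the prenyl double bond or close it onto a neighbouring oxygen, and the liberated hydroquinone may be oxidised to the quinone on contact with air.

Fallback: transprotection without protic acid, which sets out from 14 and comes back at 15. TMSOTf with 2,2'-bipyridyl in MeCN at 0 °C converts the two aryl MOM ethers into 5-hydroxy-7-methoxy-2-[4-methoxy-2,5-bis(trimethylsilyloxy)phenyl]-3-(3-methylbut-2-en-1-yl)-4H-chromen-4-one F6. Addition of water in the same flask hydrolyses F6 at neutral pH to 15.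

**Step 1.** Acylation may occur at oxygen or at another ring carbon, a second acetyl group may enter, or the electron-rich hydroquinone may be oxidised under hot Lewis-acidic conditions.

Fallback: a Fries rearrangement, which sets out from 1 and comes back at 3. Ac2O in pyridine gives 2-methoxy-1,4-phenylene diacetate F7. BF3·OEt2 at 80 °C shifts the acetyl group of the O4 ester to the neighbouring carbon para to OMe and gives 5-acetyl-4-hydroxy-2-methoxyphenyl acetate F8. K2CO3 in MeOH removes the remaining acetate to return 3.

## Further compounds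

F1 | step 5 | 4-methoxy-2,5-bis(methoxymethoxy)benzoic acid | OC(=O)c1cc(OCOC)c(OC)cc1OCOC
F2 | step 5 | 1-[2-hydroxy-4-methoxy-6-(methoxymethoxy)phenyl]ethan-1-one | CC(=O)c1c(O)cc(OC)cc1OCOC
F3 | step 5 | 2-acetyl-5-methoxy-3-(methoxymethoxy)phenyl 4-methoxy-2,5-bis(methoxymethoxy)benzoate | CC(=O)c1c(OC(=O)c2cc(OCOC)c(OC)cc2OCOC)cc(OC)cc1OCOC
F4 | step 5 | 1-[2-hydroxy-4-methoxy-6-(methoxymethoxy)phenyl]-3-[4-methoxy-2,5-bis(methoxymethoxy)phenyl]propane-1,3-dione | O=C(CC(=O)c1cc(OCOC)c(OC)cc1OCOC)c1c(O)cc(OC)cc1OCOC
F5 | step 5 | 1-[2-hydroxy-4-methoxy-6-(methoxymethoxy)phenyl]-3-[4-methoxy-2,5-bis(methoxymethoxy)phenyl]-2-(3-methylbut-2-en-1-yl)propane-1,3-dione (racemic) | O=C(C(CC=C(C)C)C(=O)c1cc(OCOC)c(OC)cc1OCOC)c1c(O)cc(OC)cc1OCOC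
F6 | step 7 | 5-hydroxy-7-methoxy-2-[4-methoxy-2,5-bis(trimethylsilyloxy)phenyl]-3-(3-methylbut-2-en-1-yl)-4H-chromen-4-one | COc1cc(O)c2c(=O)c(CC=C(C)C)c(-c3cc(O[Si](C)(C)C)c(OC)cc3O[Si](C)(C)C)oc2c1
F7 | step 1 | 2-methoxy-1,4-phenylene diacetate | COc1cc(OC(C)=O)ccc1OC(C)=O
F8 | step 1 | 5-acetyl-4-hydroxy-2-methoxyphenyl acetate | CC(=O)Oc1cc(C(C)=O)c(O)cc1OC
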